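**Retrosynthetic overview**
1. Target 12 ⇒ tetraphenol 11 (eight C–Br bonds, bromination ortho to OH) ⇒ tetramethyl ether 10 (four O–Me cleavages).
2. 10 ⇒ mono-ketone 9 + 4-methoxybenzoyl chloride 8 ⇒ 3,4-bis(4-methoxyphenyl)pyrrole 7 + 8 (the two pyrrole–C(=O) bonds, made one at a time by Friedel–Crafts acylation); 7 ⇒ diacid 6 (loss of two CO2).
3. Key disconnection: pyrrole C2–C3 and C4–C5 of 6 ⇒ anisil 3 + diethyl N-acetyliminodiacetate 2 (Hinsberg condensation: an intermolecular aldol joins the fragments, an intramolecular aldol closes the ring).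
4. Ring order: the pyrrole is the only ring made (step 2); the four benzene rings are bought and the bromines go on last.

Assumption: the target has no stereocentre (it is achiral), so the SMILES defines it completely and no stereocontrol is needed.

**Route**

Step 1
Reactants: 1 diethyl iminodiacetate
Product: 2 diethyl N-acetyliminodiacetate
Conditions: Ac2O (1.3 equiv), pyridine, cat. DMAP, CH2Cl2, 0 °C → rt
Reagents that add atoms: acetic anhydride, CC(=O)OC(C)=O
Why: N-acetylation (nucleophilic acyl substitution) of the secondary amine makes the nitrogen a non-nucleophilic amide that cannot condense with the diketone in step 2, while both α-CH2 groups stay enolisable; no stereocentre is involved.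

Step 2
Reactants: 2 diethyl N-acetyliminodiacetate; 3 4,4'-dimethoxybenzil (anisil)
Product: 6 3,4-bis(4-methoxyphenyl)-1H-pyrrole-2,5-dicarboxylic acid, via pyrrole diester 4 (not isolated), via pyrrole half-ester 5 (not isolated)
Conditions: NaOEt (3 equiv), EtOH, reflux, 16 h; then 2 M aq NaOH, reflux, 4 h; then aq HCl, 0 °C, pH 2
Reagents that add atoms: sodium hydroxide, [Na+].[OH-] (aqueous; supplies the two carboxyl OH oxygens)
Why: Hinsberg pyrrole synthesis: the ester enolate of 2 adds to one ketone of 3 in an intermolecular aldol reaction that joins the two fragments (C2–C3), the second α-CH2 closes the ring by intramolecular aldol addition to the other ketone (C4–C5), two dehydrations aromatise, ethoxide removes the activated N-acetyl group, and hydroxide converges diester and half-ester on the achiral diacid.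

Step 3
Reactants: 6 3,4-bis(4-methoxyphenyl)-1H-pyrrole-2,5-dicarboxylic acid
Product: 7 3,4-bis(4-methoxyphenyl)-1H-pyrrole
Conditions: ethanolamine, reflux (170 °C), N2, 3 h; then H2O, filter
Reagents that add atoms: none
Why: Thermal protodecarboxylation of a pyrrole-2-carboxylic acid: the electron-rich ring is protonated at each carboxyl-bearing α-carbon and loses CO2, while the methoxyaryl groups are inert.

Step 4
Reactants: 7 3,4-bis(4-methoxyphenyl)-1H-pyrrole; 8 4-methoxybenzoyl chloride
Product: 9 [3,4-bis(4-methoxyphenyl)-1H-pyrrol-2-yl](4-methoxyphenyl)methanone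
Conditions: 8 (1.05 equiv), AlCl3 (1.1 equiv), CH2Cl2, 0 °C, 20 min (preformed complex); add 7, −20 → 0 °C, 2 h; then ice/1 M aq HCl
Reagents that add atoms: none
Why: Friedel–Crafts acylation: the acylium–AlCl3 complex attacks one of the two equivalent free α-positions (the β-positions are blocked), and with one equivalent at low temperature the reaction stops at the mono-ketone because the AlCl3-complexed 2-aroylpyrrole is strongly deactivated.

Step 5
Reactants: 9 [3,4-bis(4-methoxyphenyl)-1H-pyrrol-2-yl](4-methoxyphenyl)methanone; 8 4-methoxybenzoyl chloride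
Product: 10 [3,4-bis(4-methoxyphenyl)-1H-pyrrole-2,5-diyl]bis[(4-methoxyphenyl)methanone]
Conditions: 8 (2.0 equiv), AlCl3 (3.0 equiv), ClCH2CH2Cl, 0 °C → 45 °C, 6 h; then ice/1 M aq HCl
Reagents that add atoms: none
Why: Second Friedel–Crafts acylation: with excess acylium and gentle warming, the only remaining pyrrole position (C5) of the purified mono-ketone is acylated, the pyrrole α-carbon still being more nucleophilic than the anisyl rings.

Step 6
Reactants: 10 [3,4-bis(4-methoxyphenyl)-1H-pyrrole-2,5-diyl]bis[(4-methoxyphenyl)methanone]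
Product: 11 [3,4-bis(4-hydroxyphenyl)-1H-pyrrole-2,5-diyl]bis[(4-hydroxyphenyl)methanone]
Conditions: BBr3 (10 equiv), CH2Cl2, −78 °C → rt, 16 h; then H2O, 0 °C
Reagents that add atoms: none
Why: BBr3 ether cleavage (Lewis-acid complexation, then SN2 attack of bromide on methyl) removes all four aryl methyl ethers while the diaryl ketones and the pyrrole are inert.

Step 7
Reactants: 11 [3,4-bis(4-hydroxyphenyl)-1H-pyrrole-2,5-diyl]bis[(4-hydroxyphenyl)methanone]
Product: 12 [3,4-bis(3,5-dibromo-4-hydroxyphenyl)-1H-pyrrole-2,5-diyl]bis[(3,5-dibromo-4-hydroxyphenyl)methanone] (CNP0269782.0)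
Conditions: Br2 (8.4 equiv), NaOAc (9 equiv), AcOH, rt, 4 h; aq Na2S2O3 work-up
Reagents that add atoms: bromine, BrBr
Why: Electrophilic aromatic bromination occurs at the eight positions ortho to the four phenol OH groups because the para positions are blocked and the fully substituted, doubly acylated pyrrole is unreactive; NaOAc buffers the HBr.

**Compound list**
1 | diethyl iminodiacetate | CCOC(=O)CNCC(=O)OCC | starting material
2 | diethyl N-acetyliminodiacetate | CCOC(=O)CN(C(C)=O)CC(=O)OCC | intermediate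
3 | 4,4'-dimethoxybenzil (anisil) | COc1ccc(cc1)C(=O)C(=O)c1ccc(OC)cc1 | starting material
4 | diethyl 3,4-bis(4-methoxyphenyl)-1H-pyrrole-2,5-dicarboxylate | CCOC(=O)c1[nH]c(C(=O)OCC)c(-c2ccc(OC)cc2)c1-c1ccc(OC)cc1 | intermediate
5 | 5-(ethoxycarbonyl)-3,4-bis(4-methoxyphenyl)-1H-pyrrole-2-carboxylic acid | CCOC(=O)c1[nH]c(C(=O)O)c(-c2ccc(OC)cc2)c1-c1ccc(OC)cc1 | intermediate
6 | 3,4-bis(4-methoxyphenyl)-1H-pyrrole-2,5-dicarboxylic acid | OC(=O)c1[nH]c(C(=O)O)c(-c2ccc(OC)cc2)c1-c1ccc(OC)cc1 | intermediate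
7 | 3,4-bis(4-methoxyphenyl)-1H-pyrrole | COc1ccc(cc1)-c1c[nH]cc1-c1ccc(OC)cc1 | intermediate
8 | 4-methoxybenzoyl chloride | COc1ccc(cc1)C(Cl)=O | starting material
9 | [3,4-bis(4-methoxyphenyl)-1H-pyrrol-2-yl](4-methoxyphenyl)methanone | COc1ccc(cc1)C(=O)c1[nH]cc(-c2ccc(OC)cc2)c1-c1ccc(OC)cc1 | intermediate
10 | [3,4-bis(4-methoxyphenyl)-1H-pyrrole-2,5-diyl]bis[(4-methoxyphenyl)methanone] | COc1ccc(cc1)C(=O)c1[nH]c(C(=O)c2ccc(OC)cc2)c(-c2ccc(OC)cc2)c1-c1ccc(OC)cc1 | intermediate
11 | [3,4-bis(4-hydroxyphenyl)-1H-pyrrole-2,5-diyl]bis[(4-hydroxyphenyl)methanone] | O=C(c1ccc(O)cc1)c1[nH]c(C(=O)c2ccc(O)cc2)c(-c2ccc(O)cc2)c1-c1ccc(O)cc1 | intermediate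
12 | [3,4-bis(3,5-dibromo-4-hydroxyphenyl)-1H-pyrrole-2,5-diyl]bis[(3,5-dibromo-4-hydroxyphenyl)methanone] | O=C(c1cc(Br)c(O)c(Br)c1)c1[nH]c(C(=O)c2cc(Br)c(O)c(Br)c2)c(-c2cc(Br)c(O)c(Br)c2)c1-c1cc(Br)c(O)c(Br)c1 | target

**Summary**
Total step count: 7. Longest linear sequence: 7 steps (1 → 2 → 6 → 7 → 9 → 10 → 11 → 12).

**Steps most likely to fail**

Step 5 (highest risk). The 2-aroylpyrrole 9 is deactivated, more so as its AlCl3 complex, and C5 is flanked by an aryl group, so the second acylation may stall or acylate an anisyl ring ortho to OMe. Fallback: set out from diacid 6 and convert it with CDI and then MeNHOMe·HCl (THF/DMF, rt → 40 °C) into N2,N5-dimethoxy-3,4-bis(4-methoxyphenyl)-N2,N5-dimethyl-1H-pyrrole-2,5-dicarboxamide F1. Treat F1 with excess 4-methoxyphenylmagnesium bromide (6 equiv, THF, 0 → 40 °C, then 1 M aq HCl). This is a twofold Weinreb ketone synthesis in which one equivalent is consumed by the N–H and the chelated tetrahedral intermediates prevent over-addition. It comes back to the route at 10.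

Step 2. Anisil is an electron-rich, weakly electrophilic diketone, so the condensation may give low conversion or benzilic-type by-products. Fallback: set out from 1 and N-benzylate it (BnBr, K2CO3, MeCN) to diethyl N-benzyliminodiacetate F2. Condense F2 with diethyl oxalate (NaOEt, EtOH; Hinsberg double Claisen condensation) to diethyl 1-benzyl-3,4-dihydroxy-1H-pyrrole-2,5-dicarboxylate F3. Convert F3 with Tf2O/pyridine into diethyl 1-benzyl-3,4-bis(trifluoromethylsulfonyloxy)-1H-pyrrole-2,5-dicarboxylate F4. Couple F4 twice with 4-methoxyphenylboronic acid (Pd(PPh3)4, aq Na2CO3, THF, reflux; Suzuki–Miyaura) to diethyl 1-benzyl-3,4-bis(4-methoxyphenyl)-1H-pyrrole-2,5-dicarboxylate F5. Hydrogenolyse the N-benzyl group of F5 (H2, Pd/C, AcOH, 60 °C) to come back at diester 4, which is saponified to 6 as in the second half of step 2.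

Step 4. The free, electron-rich pyrrole 7 is acid-sensitive and may oligomerise or give mono/bis mixtures under AlCl3. Fallback: set out from pyrrole 7 and heat it with 4-methoxy-N,N-dimethylbenzamide and POCl3 (ClCH2CH2Cl, reflux; Vilsmeier–Haack aroylation, which stops cleanly after one aroylation) to give {[3,4-bis(4-methoxyphenyl)-1H-pyrrol-2-yl](4-methoxyphenyl)methylidene}dimethylammonium chloride F6. Hydrolyse F6 with aq NaOAc at reflux. This comes back to the route at 9.

**Further compounds**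
F1 | step 5 | N2,N5-dimethoxy-3,4-bis(4-methoxyphenyl)-N2,N5-dimethyl-1H-pyrrole-2,5-dicarboxamide | CON(C)C(=O)c1[nH]c(C(=O)N(C)OC)c(-c2ccc(OC)cc2)c1-c1ccc(OC)cc1
F2 | step 2 | diethyl N-benzyliminodiacetate | CCOC(=O)CN(Cc1ccccc1)CC(=O)OCC
F3 | step 2 | diethyl 1-benzyl-3,4-dihydroxy-1H-pyrrole-2,5-dicarboxylate | CCOC(=O)c1c(O)c(O)c(C(=O)OCC)n1Cc1ccccc1
F4 | step 2 | diethyl 1-benzyl-3,4-bis(trifluoromethylsulfonyloxy)-1H-pyrrole-2,5-dicarboxylate | CCOC(=O)c1c(OS(=O)(=O)C(F)(F)F)c(OS(=O)(=O)C(F)(F)F)c(C(=O)OCC)n1Cc1ccccc1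
F5 | step 2 | diethyl 1-benzyl-3,4-bis(4-methoxyphenyl)-1H-pyrrole-2,5-dicarboxylate | CCOC(=O)c1c(-c2ccc(OC)cc2)c(-c2ccc(OC)cc2)c(C(=O)OCC)n1Cc1ccccc1
F6 | step 4 | {[3,4-bis(4-methoxyphenyl)-1H-pyrrol-2-yl](4-methoxyphenyl)methylidene}dimethylammonium chloride | C[N+](C)=C(c1ccc(OC)cc1)c1[nH]cc(-c2ccc(OC)cc2)c1-c1ccc(OC)cc1.[Cl-]
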